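**Retrosynthetic overview**
- Ring C is closed last by oxidative cyclisation of a 2'-hydroxychalcone, forming O1–C2 and then C2=C3.
- The chalcone is cut at Cα=Cβ (Claisen–Schmidt) into 2'-hydroxy-3',4',5',6'-tetramethoxyacetophenone (ring A) and unprotected isovanillin (ring B). Isovanillin already carries the free 3'-OH, so no protecting group or late demethylation is needed.
- In the acetophenone, the future C8–OMe comes from copper-catalysed methoxylation of an aryl bromide. The bromide comes from bromination of the Friedel–Crafts acetylation product of 3,4,5-trimethoxyphenol.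
- Rings A and B are bought as benzene rings, and ring C is the only ring formed.

Assumption: the target is achiral with no stereocentre, so "single enantiomer" calls for no stereocontrol. The only stereo-elements on the way (the E alkene and the transient sp3 centres) are erased in the last step.

Step 1
Reactants: 1 3,4,5-trimethoxyphenol
Product: 2 1-(6-hydroxy-2,3,4-trimethoxyphenyl)ethanone
Conditions: AcOH, BF3·OEt2 (4 equiv), 85 °C, 3 h; then ice-water
Reagents that add atoms: acetic acid CC(=O)O
Why: BF3-promoted Friedel–Crafts acylation: the two ring C–H positions are equivalent and both ortho to the OH, so only one ketone can form, and its chelated, deactivated ring does not acylate twice; no stereocentre is made.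

Step 2
Reactants: 2 1-(6-hydroxy-2,3,4-trimethoxyphenyl)ethanone
Product: 3 1-(3-bromo-2-hydroxy-4,5,6-trimethoxyphenyl)ethanone
Conditions: NBS (1.05 equiv), MeCN, 0 °C to rt, dark, 2 h
Reagents that add atoms: N-bromosuccinimide O=C1CCC(=O)N1Br
Why: Electrophilic aromatic bromination: the one remaining ring C–H is ortho to the OH and to an OMe group, so ionic ring bromination is much faster than alpha-bromination of the hydrogen-bonded ketone.

Step 3
Reactants: 3 1-(3-bromo-2-hydroxy-4,5,6-trimethoxyphenyl)ethanone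
Product: 4 1-(2-hydroxy-3,4,5,6-tetramethoxyphenyl)ethanone
Conditions: NaOMe (25% in MeOH, 6 equiv), CuBr (0.2 equiv), DMF, 110 °C, N2, 5 h; then 2 M HCl
Reagents that add atoms: sodium methoxide C[O-].[Na+]
Why: Ullmann-type methoxylation catalysed by monovalent copper: methoxide replaces bromide on the ring just as in the conversion of 5-bromovanillin into syringaldehyde, where a free ortho-OH and a carbonyl group are likewise tolerated.

Step 4
Reactants: 4 1-(2-hydroxy-3,4,5,6-tetramethoxyphenyl)ethanone; 5 isovanillin (3-hydroxy-4-methoxybenzaldehyde)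
Product: 7 (E)-3-(3-hydroxy-4-methoxyphenyl)-1-(2-hydroxy-3,4,5,6-tetramethoxyphenyl)prop-2-en-1-one, via aldol adduct 6 (not isolated)
Conditions: KOH (50% aq, 10 equiv), EtOH, N2, rt, 48 h; then 2 M HCl, 0 °C
Reagents that add atoms: none
Why: Claisen–Schmidt condensation (crossed aldol, then E1cB dehydration of 6): 5 cannot enolise, its OH is meta to the CHO so the phenoxide barely lowers the electrophilicity, and the conjugated E alkene is the thermodynamic product.

Step 5
Reactants: 7 (E)-3-(3-hydroxy-4-methoxyphenyl)-1-(2-hydroxy-3,4,5,6-tetramethoxyphenyl)prop-2-en-1-one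
Product: 9 3'-demethylnobiletin (2-(3-hydroxy-4-methoxyphenyl)-5,6,7,8-tetramethoxy-4H-chromen-4-one), via 3-iodoflavanone 8 (not isolated)
Conditions: I2 (10 mol%), DMSO, 120 °C, 3 h
Reagents that add atoms: none
Why: Iodine-catalysed oxidative cyclisation of a 2'-hydroxychalcone in DMSO: iodine-triggered oxa-Michael-type ring closure gives 8, loss of HI installs C2=C3, DMSO reoxidises HI to I2, and the two transient stereocentres disappear in the planar achiral pyranone.

**Compound list**
1 | 3,4,5-trimethoxyphenol | COc1cc(O)cc(OC)c1OC | starting material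
2 | 1-(6-hydroxy-2,3,4-trimethoxyphenyl)ethanone | CC(=O)c1c(O)cc(OC)c(OC)c1OC | intermediate
3 | 1-(3-bromo-2-hydroxy-4,5,6-trimethoxyphenyl)ethanone | CC(=O)c1c(O)c(Br)c(OC)c(OC)c1OC | intermediate
4 | 1-(2-hydroxy-3,4,5,6-tetramethoxyphenyl)ethanone | CC(=O)c1c(O)c(OC)c(OC)c(OC)c1OC | intermediate
5 | isovanillin (3-hydroxy-4-methoxybenzaldehyde) | COc1ccc(C=O)cc1O | starting material
6 | aldol adduct, 3-hydroxy-3-(3-hydroxy-4-methoxyphenyl)-1-(2-hydroxy-3,4,5,6-tetramethoxyphenyl)propan-1-one (racemic, not isolated) | COc1ccc(C(O)CC(=O)c2c(O)c(OC)c(OC)c(OC)c2OC)cc1O | intermediate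
7 | (E)-3-(3-hydroxy-4-methoxyphenyl)-1-(2-hydroxy-3,4,5,6-tetramethoxyphenyl)prop-2-en-1-one | COc1ccc(/C=C/C(=O)c2c(O)c(OC)c(OC)c(OC)c2OC)cc1O | intermediate
8 | trans-2-(3-hydroxy-4-methoxyphenyl)-3-iodo-5,6,7,8-tetramethoxychroman-4-one (racemic, one enantiomer drawn, not isolated) | COc1ccc([C@@H]2Oc3c(OC)c(OC)c(OC)c(OC)c3C(=O)[C@H]2I)cc1O | intermediate
9 | 3'-demethylnobiletin, 2-(3-hydroxy-4-methoxyphenyl)-5,6,7,8-tetramethoxy-4H-chromen-4-one (achiral) | COc1ccc(-c2cc(=O)c3c(OC)c(OC)c(OC)c(OC)c3o2)cc1O | target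

Total step count: 5.
Longest linear sequence: 5 (1 → 2 → 3 → 4 → 7 → 9).

**Three steps most likely to fail**

**Step 3 (methoxylation).**
- Risk: the bromide is flanked on both sides and sits next to a phenoxide. Reduction back to 2 or slow turnover may therefore beat C–O coupling.
- Fallback: the fifth oxygen is brought in by oxidation of a C–H bond instead of by coupling. It sets out from 1 and comes back at 4.
- O-Methylation of 1 (MeI, K2CO3, acetone, reflux) gives 1,2,3,5-tetramethoxybenzene F1.
- AcCl and AlCl3 in Et2O acetylate it to 1-(2,3,4,6-tetramethoxyphenyl)ethanone F2.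
- In the same flask this loses the crowded methyl group next to the carbonyl by chelation-assisted cleavage, giving 1-(2-hydroxy-3,4,6-trimethoxyphenyl)ethanone F3.
- Elbs persulfate oxidation (K2S2O8, aq NaOH, rt) attacks the only free position, para to the phenoxide. This gives potassium 3-acetyl-4-hydroxy-2,5,6-trimethoxyphenyl sulfate F4.
- Hot dilute HCl hydrolyses it to 1-(2,5-dihydroxy-3,4,6-trimethoxyphenyl)ethanone F5.
- One equivalent of MeI with K2CO3 in acetone methylates only the 5-OH, because the 2-OH is held in the hydrogen bond to the ketone. This gives 4.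

**Step 4 (condensation with the free phenol).**
- Risk: in strong base both partners are phenoxides. Conversion may be slow, and the electron-rich phenoxide of 5 may be air-oxidised.
- Fallback: the OH is masked as an acid-labile acetal for the C–C bond formation only. It sets out from 5 (with 4 as partner) and comes back at 7.
- MOMCl and iPr2NEt in CH2Cl2 at 0 °C to rt turn 5 into 4-methoxy-3-(methoxymethoxy)benzaldehyde F6.
- Condensation with 4 (KOH, EtOH, rt) gives (E)-1-(2-hydroxy-3,4,5,6-tetramethoxyphenyl)-3-[4-methoxy-3-(methoxymethoxy)phenyl]prop-2-en-1-one F7.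
- HCl in MeOH at 40 °C removes the acetal and gives 7.

**Step 5 (oxidative cyclisation).**
- Risk: the free guaiacol-type ring B may be iodinated. HI at 120 °C may also cleave the 5-OMe group peri to the carbonyl.
- Fallback: ring C is built at the flavone oxidation level through a 1,3-diketone, so no oxidation, iodine or HI is involved. It sets out from 4 and comes back at 9.
- Crossed Claisen condensation of 4 with commercial methyl 3-(benzyloxy)-4-methoxybenzoate F8 (NaH, 4 equiv, THF, reflux) gives 1-[3-(benzyloxy)-4-methoxyphenyl]-3-(2-hydroxy-3,4,5,6-tetramethoxyphenyl)propane-1,3-dione F9.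
- Catalytic H2SO4 in AcOH at 100 °C cyclodehydrates it to 2-[3-(benzyloxy)-4-methoxyphenyl]-5,6,7,8-tetramethoxy-4H-chromen-4-one F10.
- Hydrogenolysis (H2, 1 atm, 10% Pd/C, EtOAc–MeOH, rt) removes the benzyl group without touching the pyranone and gives 9.

**Further compounds**
F1 | step 3 | 1,2,3,5-tetramethoxybenzene | COc1cc(OC)c(OC)c(OC)c1
F2 | step 3 | 1-(2,3,4,6-tetramethoxyphenyl)ethanone | CC(=O)c1c(OC)cc(OC)c(OC)c1OC
F3 | step 3 | 1-(2-hydroxy-3,4,6-trimethoxyphenyl)ethanone | CC(=O)c1c(OC)cc(OC)c(OC)c1O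
F4 | step 3 | potassium 3-acetyl-4-hydroxy-2,5,6-trimethoxyphenyl sulfate | CC(=O)c1c(OC)c(OS(=O)(=O)[O-])c(OC)c(OC)c1O.[K+]
F5 | step 3 | 1-(2,5-dihydroxy-3,4,6-trimethoxyphenyl)ethanone | CC(=O)c1c(OC)c(O)c(OC)c(OC)c1O
F6 | step 4 | 4-methoxy-3-(methoxymethoxy)benzaldehyde | COCOc1cc(C=O)ccc1OC
F7 | step 4 | (E)-1-(2-hydroxy-3,4,5,6-tetramethoxyphenyl)-3-[4-methoxy-3-(methoxymethoxy)phenyl]prop-2-en-1-one | COCOc1cc(/C=C/C(=O)c2c(O)c(OC)c(OC)c(OC)c2OC)ccc1OC
F8 | step 5 | methyl 3-(benzyloxy)-4-methoxybenzoate | COC(=O)c1ccc(OC)c(OCc2ccccc2)c1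
F9 | step 5 | 1-[3-(benzyloxy)-4-methoxyphenyl]-3-(2-hydroxy-3,4,5,6-tetramethoxyphenyl)propane-1,3-dione | COc1ccc(C(=O)CC(=O)c2c(O)c(OC)c(OC)c(OC)c2OC)cc1OCc1ccccc1
F10 | step 5 | 2-[3-(benzyloxy)-4-methoxyphenyl]-5,6,7,8-tetramethoxy-4H-chromen-4-one | COc1ccc(-c2cc(=O)c3c(OC)c(OC)c(OC)c(OC)c3o2)cc1OCc1ccccc1
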